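Rings A of both flavanone units (C4a, C5–C8, C8a and C4a'', C5''–C8a'') are acylphloroglucinols attached to C4 and C4'' that differ only at O7 (free) and O7'' (methyl). The route therefore disconnects the C4a–C5 and C4a''–C5'' ring bonds and encodes that difference in two 4-alkoxy-2-pyrones. In one operation Mg(OMe)2 refolds both masked triketide arms of an (E,E)-2,3-bis(4-methoxybenzylidene)-1,4-diketone, one arm a 4-benzyloxy- and the other a 4-methoxy-2-pyron-6-ylmethyl ketone, into an α,α'-linked bis(2'-hydroxychalcone), closing two benzene rings and creating no stereocentre. The four stereocentres (2R,3R,2''R,3''R, both heterocycles 2,3-cis) follow from a catalyst-controlled double oxa-Michael closure.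

Key step: step 8

Remarks on the chemistry (assumptions)
- Read from its SMILES, the target is (2R,3R,2''R,3''R), with H-2/H-3 and H-2''/H-3'' cis in both heterocycles. C3 and C3'' are thus the kinetic, epimerisable centres and must see neither base nor heat once they are set.
- All bis(4-methoxybenzylidene) intermediates are handled with exclusion of light, because such diaryl dienes isomerise and electrocyclise photochemically.

Step 1
Reactants: 1 dimethyl succinate; 2 4-methoxybenzaldehyde
Product: 3 (E)-3-(methoxycarbonyl)-4-(4-methoxyphenyl)but-3-enoic acid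
Conditions: NaOMe (1.5 equiv), MeOH, reflux; then aq. HCl
Reagents that add atoms: none
Why: Stobbe condensation, in which the succinate enolate adds to the aldehyde, the alkoxide lactonises onto the remote ester and E1cB opening of the paraconate gives the half-ester carboxylate irreversibly, with the aryl group trans to the ester carbonyl (E) for steric reasons.

Step 2
Reactants: 3 (E)-3-(methoxycarbonyl)-4-(4-methoxyphenyl)but-3-enoic acid
Product: 4 dimethyl (E)-2-(4-methoxybenzylidene)succinate
Conditions: MeOH, H2SO4 (cat.), reflux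
Reagents that add atoms: methanol, CO
Why: Fischer esterification of the saturated carboxylic acid restores the CH2–CO2Me unit that must be enolised in the second condensation and leaves the conjugated ester and the alkene untouched.

Step 3
Reactants: 4 dimethyl (E)-2-(4-methoxybenzylidene)succinate; 2 4-methoxybenzaldehyde
Product: 6 (2E,3E)-2,3-bis(4-methoxybenzylidene)succinic acid, via half-ester 5 (not isolated)
Conditions: NaOMe (2 equiv), MeOH, reflux; then aq. NaOH, reflux; then aq. HCl
Reagents that add atoms: sodium hydroxide (NaOH), [Na+].[OH-]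
Why: A second Stobbe condensation at the only enolisable CH2 group gives the (E,E)-half-ester by the same lactone and E1cB sequence, and saponification of its remaining hindered ester in the same pot gives the bis(arylidene)succinic (fulgenic) acid, a class of compound classically made in this way.

Step 4
Reactants: 6 (2E,3E)-2,3-bis(4-methoxybenzylidene)succinic acid
Product: 7 (3E,4E)-3,4-bis(4-methoxybenzylidene)dihydrofuran-2,5-dione
Conditions: AcCl, CH2Cl2, rt, dark
Reagents that add atoms: none
Why: Acetyl chloride dehydrates the 1,4-diacid through a mixed anhydride to the five-membered cyclic anhydride (fulgide formation) at room temperature, so that neither heat nor light can isomerise the (E,E) diene.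

Step 5
Reactants: 7 (3E,4E)-3,4-bis(4-methoxybenzylidene)dihydrofuran-2,5-dione; 8 4-methoxy-6-methyl-2H-pyran-2-one
Product: 10 (2E,3E)-2,3-bis(4-methoxybenzylidene)-5-(4-methoxy-2-oxo-2H-pyran-6-yl)-4-oxopentanoic acid, via 6-lithiomethyl-4-methoxy-2-pyrone 9 (not isolated)
Conditions: 8 (2.2 equiv), LiN(SiMe3)2 (2.2 equiv), THF, −78 °C; then 7, −78 to −40 °C; then cold 1 M HCl
Reagents that add atoms: none
Why: LiN(SiMe3)2 removes a proton from the 6-methyl group (vinylogous enolisation) and the dienolate 9 is C-acylated by the symmetric anhydride with ring opening (Claisen-type acylation), the lithium carboxylate that is released and the enolate formed from the acidic new methylene group by the second equivalent of 9 protecting the product against a second addition.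

Step 6
Reactants: 11 4-hydroxy-6-methyl-2H-pyran-2-one
Product: 12 4-(benzyloxy)-6-methyl-2H-pyran-2-one
Conditions: BnOH, PPh3, diisopropyl azodicarboxylate, THF, 0 °C to rt
Reagents that add atoms: benzyl alcohol, OCc1ccccc1
Why: Mitsunobu etherification of the acidic 4-hydroxyl group (a vinylogous carboxylic acid) alkylates on oxygen and avoids the C3-benzylation that benzyl halides and base can give.

Step 7
Reactants: 10 (2E,3E)-2,3-bis(4-methoxybenzylidene)-5-(4-methoxy-2-oxo-2H-pyran-6-yl)-4-oxopentanoic acid; 12 4-(benzyloxy)-6-methyl-2H-pyran-2-one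
Product: 15 (3E,4E)-1-[4-(benzyloxy)-2-oxo-2H-pyran-6-yl]-6-(4-methoxy-2-oxo-2H-pyran-6-yl)-3,4-bis(4-methoxybenzylidene)hexane-2,5-dione, via imidazolide 13 (not isolated), via 6-lithiomethyl-4-benzyloxy-2-pyrone 14 (not isolated)
Conditions: 10, 1,1'-carbonyldiimidazole (1.05 equiv), THF, 0 °C to rt; this solution added to 12 (2.2 equiv) and LiN(SiMe3)2 (4.4 equiv), THF, −78 °C; then cold 1 M HCl
Reagents that add atoms: none
Why: Claisen-type C-acylation of the lithiated 4-alkoxy-6-methyl-2-pyrone 14 by the N-acylimidazole 13, in which the excess base first converts imidazole and the acidic methylene group of 13 into their anions so that the first ketone is masked as its enolate, and the product is again protected as its enolate until the acidic quench.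

Step 8
Reactants: 15 (3E,4E)-1-[4-(benzyloxy)-2-oxo-2H-pyran-6-yl]-6-(4-methoxy-2-oxo-2H-pyran-6-yl)-3,4-bis(4-methoxybenzylidene)hexane-2,5-dione
Product: 17 (2E,3E)-1-[4-(benzyloxy)-2,6-dihydroxyphenyl]-4-(2,6-dihydroxy-4-methoxyphenyl)-2,3-bis(4-methoxybenzylidene)butane-1,4-dione, via ring-opened bis(methyl ester) 16 (not isolated)
Conditions: Mg(OMe)2 (8 equiv), MeOH, reflux, argon, dark; then poured into ice-cold 1 M HCl
Reagents that add atoms: none
Why: Mg(OMe)2 first turns both acidic pyronylmethyl ketones into chelated magnesium enolates and then opens each lactone at the pyrone carbonyl carbon by methanolysis to the methyl (2E)-3-alkoxy-5,7-dioxoalk-2-enoate chain drawn in 16, in which the former ring double bond holds the ester cis to the chain; a direct attack of the methylene carbon on the carbonyl group of the intact pyrone is not possible, because the planar ring holds the two carbons far apart on either side of the ring oxygen. In each chain the carbon between the two ketones (future C4a or C4a'') then acylates the ester carbon, which becomes one of the two equivalent hydroxyl-bearing ortho carbons (C5/C8a or C5''/C8a''), in a 6-exo-trig Dieckmann (Claisen-type) closure; methoxide leaves and enolisation of the cyclic triketone gives benzene ring A of unit 1 and, in the same way, ring A of unit 2. The closest known reaction is the Mg(OMe)2-mediated recyclisation of 6-(2-oxoalkyl)-4-methoxy-2-pyrones and of 3,5,7-triketo esters to acylphloroglucinols. No stereocentre is formed, and the thermodynamic (E,E) geometry of the two benzylidene groups is kept. The step needs C-acylation instead of the aldol mode, which is secured by the magnesium chelate of the 1,3-diketone, by the enol ether that makes C3 of each pyrone a poor nucleophile and by the hindered, cross-conjugated side-chain ketone as a poor aldol acceptor; full enolisation of both ketones also prevents the cyclopentenone aldol of the 1,4-diketone. The 2',6'-dihydroxychalcones must stay open, which their magnesium phenoxide chelates and the inverse quench into cold acid should ensure, so that C2, C3, C2'' and C3'' are left for step 9.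

Step 9
Reactants: 17 (2E,3E)-1-[4-(benzyloxy)-2,6-dihydroxyphenyl]-4-(2,6-dihydroxy-4-methoxyphenyl)-2,3-bis(4-methoxybenzylidene)butane-1,4-dione
Product: 20 (2R,3R)-7-(benzyloxy)-5-hydroxy-3-[(2R,3R)-5-hydroxy-7-methoxy-2-(4-methoxyphenyl)-4-oxochroman-3-yl]-2-(4-methoxyphenyl)chroman-4-one, via 7-benzyloxyflavanone chalcone 18 (not isolated), via 7-methoxyflavanone chalcone 19 (not isolated)
Conditions: 1-[3,5-bis(trifluoromethyl)phenyl]-3-[(8S,9S)-6'-methoxycinchonan-9-yl]thiourea (quinine-derived, 20 mol %), toluene/CH2Cl2, −25 °C, dark; then filtration through silica with AcOH-doped eluent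
Reagents that add atoms: none
Why: Proposed new method: the quinuclidine nitrogen of the bifunctional catalyst acts as a general base on one ortho-hydroxyl group of each 2',6'-dihydroxychalcone while the thiourea binds the chelated carbonyl oxygen, so that O1 (then O1'') should add to one enantioface of C2 (C2'') in a 6-endo-trig oxa-Michael closure under catalyst control (R at both centres, the two closures being independent, so that an error in one of them ends in a separable diastereomer), and the dienol so formed is protonated at C3 (C3'') by the ammonium ion from the face opposite to the new pseudo-axial 2-aryl group (substrate control, kinetic), which places H-3 cis to H-2 and gives the 2,3-cis ring; the closest known reactions are the cinchona-thiourea-catalysed oxa-Michael cyclisation of α-alkoxycarbonyl-2'-hydroxychalcones to flavanones and the kinetic cis-selective protonation of 2-aryl-3-substituted chroman-4-one enolates, neither of which has been shown on an α-alkenyl chalcone or twice in one molecule.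

Step 10
Reactants: 20 (2R,3R)-7-(benzyloxy)-5-hydroxy-3-[(2R,3R)-5-hydroxy-7-methoxy-2-(4-methoxyphenyl)-4-oxochroman-3-yl]-2-(4-methoxyphenyl)chroman-4-one
Product: 21 (2R,3R)-5,7-dihydroxy-3-[(2R,3R)-5-hydroxy-7-methoxy-2-(4-methoxyphenyl)-4-oxochroman-3-yl]-2-(4-methoxyphenyl)chroman-4-one (CNP0184936.2)
Conditions: H2 (1 atm), Pd/C (10 wt% palladium on carbon), EtOAc, rt
Reagents that add atoms: none
Why: Hydrogenolysis of the aryl benzyl ether on palladium under neutral conditions, which is much faster than cleavage of the benzylic C2–O1 and C2''–O1'' bonds or reduction of the chelated ketones and exposes C3 and C3'' to neither acid nor base.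

Compound list
1 | dimethyl succinate | COC(=O)CCC(=O)OC | starting material
2 | 4-methoxybenzaldehyde | COc1ccc(C=O)cc1 | starting material
3 | (E)-3-(methoxycarbonyl)-4-(4-methoxyphenyl)but-3-enoic acid | OC(=O)C/C(=C\c1ccc(OC)cc1)C(=O)OC | intermediate
4 | dimethyl (E)-2-(4-methoxybenzylidene)succinate | COC(=O)C/C(=C\c1ccc(OC)cc1)C(=O)OC | intermediate
5 | (2E,3E)-4-methoxy-2,3-bis(4-methoxybenzylidene)-4-oxobutanoic acid (half-ester, present as its sodium salt) | COc1ccc(/C=C(C(=O)OC)\C(=C/c2ccc(OC)cc2)C(=O)O)cc1 | intermediate (not isolated)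
6 | (2E,3E)-2,3-bis(4-methoxybenzylidene)succinic acid | COc1ccc(/C=C(C(=O)O)\C(=C/c2ccc(OC)cc2)C(=O)O)cc1 | intermediate
7 | (3E,4E)-3,4-bis(4-methoxybenzylidene)dihydrofuran-2,5-dione | COc1ccc(/C=C2/C(=O)OC(=O)/C2=C/c2ccc(OC)cc2)cc1 | intermediate
8 | 4-methoxy-6-methyl-2H-pyran-2-one | COc1cc(C)oc(=O)c1 | starting material
9 | 6-lithiomethyl-4-methoxy-2H-pyran-2-one | [Li]Cc1cc(OC)cc(=O)o1 | intermediate (not isolated)
10 | (2E,3E)-2,3-bis(4-methoxybenzylidene)-5-(4-methoxy-2-oxo-2H-pyran-6-yl)-4-oxopentanoic acid | COc1ccc(/C=C(C(=O)O)\C(=C/c2ccc(OC)cc2)C(=O)Cc2cc(OC)cc(=O)o2)cc1 | intermediate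
11 | 4-hydroxy-6-methyl-2H-pyran-2-one | Cc1cc(O)cc(=O)o1 | starting material
12 | 4-(benzyloxy)-6-methyl-2H-pyran-2-one | Cc1cc(OCc2ccccc2)cc(=O)o1 | intermediate
13 | (2E,3E)-1-(imidazol-1-yl)-2,3-bis(4-methoxybenzylidene)-5-(4-methoxy-2-oxo-2H-pyran-6-yl)pentane-1,4-dione (imidazolide of 10) | COc1ccc(/C=C(C(=O)n2ccnc2)\C(=C/c2ccc(OC)cc2)C(=O)Cc2cc(OC)cc(=O)o2)cc1 | intermediate (not isolated)
14 | 4-(benzyloxy)-6-lithiomethyl-2H-pyran-2-one | [Li]Cc1cc(OCc2ccccc2)cc(=O)o1 | intermediate (not isolated)
15 | (3E,4E)-1-[4-(benzyloxy)-2-oxo-2H-pyran-6-yl]-6-(4-methoxy-2-oxo-2H-pyran-6-yl)-3,4-bis(4-methoxybenzylidene)hexane-2,5-dione | COc1ccc(/C=C(C(=O)Cc2cc(OCc3ccccc3)cc(=O)o2)\C(=C/c2ccc(OC)cc2)C(=O)Cc2cc(OC)cc(=O)o2)cc1 | intermediate (precursor of the key step)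
16 | dimethyl (2E,8E,9E,14E)-3-(benzyloxy)-14-methoxy-8,9-bis(4-methoxybenzylidene)-5,7,10,12-tetraoxohexadeca-2,14-dienedioate (drawn with both lactones opened; each arm passes through this stage independently, as its magnesium enolate) | COc1ccc(/C=C(C(=O)CC(=O)C/C(OCc2ccccc2)=C\C(=O)OC)\C(=C/c2ccc(OC)cc2)C(=O)CC(=O)C/C(OC)=C\C(=O)OC)cc1 | intermediate (not isolated)
17 | (2E,3E)-1-[4-(benzyloxy)-2,6-dihydroxyphenyl]-4-(2,6-dihydroxy-4-methoxyphenyl)-2,3-bis(4-methoxybenzylidene)butane-1,4-dione | COc1ccc(/C=C(C(=O)c2c(O)cc(OCc3ccccc3)cc2O)\C(=C/c2ccc(OC)cc2)C(=O)c2c(O)cc(OC)cc2O)cc1 | intermediate (product of the key step)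
18 | (2R,3R)-7-(benzyloxy)-3-[(E)-3-(2,6-dihydroxy-4-methoxyphenyl)-1-(4-methoxyphenyl)-3-oxoprop-1-en-2-yl]-5-hydroxy-2-(4-methoxyphenyl)chroman-4-one | COc1ccc([C@@H]2Oc3cc(OCc4ccccc4)cc(O)c3C(=O)[C@@H]2\C(=C/c2ccc(OC)cc2)C(=O)c2c(O)cc(OC)cc2O)cc1 | intermediate (not isolated)
19 | (2R,3R)-3-[(E)-3-[4-(benzyloxy)-2,6-dihydroxyphenyl]-1-(4-methoxyphenyl)-3-oxoprop-1-en-2-yl]-5-hydroxy-7-methoxy-2-(4-methoxyphenyl)chroman-4-one | COc1ccc(/C=C(/C(=O)c2c(O)cc(OCc3ccccc3)cc2O)[C@H]2C(=O)c3c(O)cc(OC)cc3O[C@H]2c2ccc(OC)cc2)cc1 | intermediate (not isolated)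
20 | (2R,3R)-7-(benzyloxy)-5-hydroxy-3-[(2R,3R)-5-hydroxy-7-methoxy-2-(4-methoxyphenyl)-4-oxochroman-3-yl]-2-(4-methoxyphenyl)chroman-4-one | COc1ccc([C@@H]2Oc3cc(OCc4ccccc4)cc(O)c3C(=O)[C@@H]2[C@H]2C(=O)c3c(O)cc(OC)cc3O[C@H]2c2ccc(OC)cc2)cc1 | intermediate
21 | (2R,3R)-5,7-dihydroxy-3-[(2R,3R)-5-hydroxy-7-methoxy-2-(4-methoxyphenyl)-4-oxochroman-3-yl]-2-(4-methoxyphenyl)chroman-4-one | COc1ccc([C@@H]2Oc3cc(O)cc(O)c3C(=O)[C@@H]2[C@H]2C(=O)c3c(O)cc(OC)cc3O[C@H]2c2ccc(OC)cc2)cc1 | target

Total step count: 10. Longest linear sequence: 9 steps (steps 1 to 5 and 7 to 10); step 6 is a one-step branch.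

Steps most likely to fail

1. Step 9 (Proposed new method). What may go wrong:
- weak enantiofacial control on a twisted, α-branched enone;
- a mismatched second closure that leads to the meso-type cis,cis diastereomer;
- protonation of the dienol at the γ-carbon instead of C3;
- epimerisation of C3/C3'' into the trans series, or ring reopening by the amine.

The catalyst is chosen for the R sense at C2 and C2''. Should the first run show the opposite sense, its quinidine-derived pseudoenantiomer takes its place.

Fallback with known chemistry, from 17 back to 20: both chalcones are closed by the ordinary base-mediated chalcone–flavanone isomerisation with an achiral amine (Et3N, CH2Cl2/MeOH, 0 °C, quenched with AcOH before equilibration). The diastereomers are separated by chromatography. The racemic cis,cis isomer, which consists of 20 and its mirror image (2S,3S)-7-(benzyloxy)-5-hydroxy-3-[(2S,3S)-5-hydroxy-7-methoxy-2-(4-methoxyphenyl)-4-oxochroman-3-yl]-2-(4-methoxyphenyl)chroman-4-one F1, is resolved by preparative HPLC on a polysaccharide chiral stationary phase. 20 then enters step 10.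

2. Step 8. What may go wrong:
- aldol-mode folding, or a cyclopentenone aldol of the 1,4-diketone, competing with C-acylation;
- exchange of the benzyloxy group at C4 of the pyrone by methoxide before the ring is refolded;
- unselective closure of the chalcones in the basic medium.

Fallback with known directed-lithiation and acylation chemistry and no pyrone, from 7 back to 17: 1-methoxy-3,5-bis(methoxymethoxy)benzene F2 is lithiated between its two methoxymethoxy groups (n-BuLi, THF, 0 °C) to [4-methoxy-2,6-bis(methoxymethoxy)phenyl]lithium F3. F3 opens anhydride 7 at −78 °C to (2E,3E)-4-[4-methoxy-2,6-bis(methoxymethoxy)phenyl]-2,3-bis(4-methoxybenzylidene)-4-oxobutanoic acid F4. 1,1'-Carbonyldiimidazole converts this acid, which has no enolisable position, into its imidazolide F5. This acylates [4-(benzyloxy)-2,6-bis(methoxymethoxy)phenyl]lithium F7, made in the same way from 1-(benzyloxy)-3,5-bis(methoxymethoxy)benzene F6, to give (2E,3E)-1-[4-(benzyloxy)-2,6-bis(methoxymethoxy)phenyl]-4-[4-methoxy-2,6-bis(methoxymethoxy)phenyl]-2,3-bis(4-methoxybenzylidene)butane-1,4-dione F8. HCl in MeOH at room temperature removes the four acetals and gives 17.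

3. Step 7. What may go wrong:
- consumption of the activated acid by the enolisable ketone of the same molecule (enol lactonisation, pseudo-acid chemistry) or by self-condensation;
- competition of the silylamide as a nucleophile.

Fallback, from 10 back to 15, which makes that reactivity the route: 10 is dehydrated (Ac2O, NaOAc, 60 °C) to the enol lactone (3E,4E,5Z)-5-[(4-methoxy-2-oxo-2H-pyran-6-yl)methylidene]-3,4-bis(4-methoxybenzylidene)dihydrofuran-2(3H)-one F9, which is isolated. It is opened at its lactone carbonyl group by 14 (from 12 and LiN(SiMe3)2, THF, −78 °C) in a Fujimoto–Belleau-type addition of a carbanion to an enol lactone. The enolate of the first ketone is the leaving group and stays masked until the quench, which gives 15.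

Further compounds
F1 | step 9 | (2S,3S)-7-(benzyloxy)-5-hydroxy-3-[(2S,3S)-5-hydroxy-7-methoxy-2-(4-methoxyphenyl)-4-oxochroman-3-yl]-2-(4-methoxyphenyl)chroman-4-one | COc1ccc([C@H]2Oc3cc(OCc4ccccc4)cc(O)c3C(=O)[C@H]2[C@@H]2C(=O)c3c(O)cc(OC)cc3O[C@@H]2c2ccc(OC)cc2)cc1
F2 | step 8 | 1-methoxy-3,5-bis(methoxymethoxy)benzene | COCOc1cc(OC)cc(OCOC)c1
F3 | step 8 | [4-methoxy-2,6-bis(methoxymethoxy)phenyl]lithium | [Li]c1c(OCOC)cc(OC)cc1OCOC
F4 | step 8 | (2E,3E)-4-[4-methoxy-2,6-bis(methoxymethoxy)phenyl]-2,3-bis(4-methoxybenzylidene)-4-oxobutanoic acid | COc1ccc(/C=C(C(=O)O)\C(=C/c2ccc(OC)cc2)C(=O)c2c(OCOC)cc(OC)cc2OCOC)cc1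
F5 | step 8 | (2E,3E)-1-(imidazol-1-yl)-4-[4-methoxy-2,6-bis(methoxymethoxy)phenyl]-2,3-bis(4-methoxybenzylidene)butane-1,4-dione | COc1ccc(/C=C(C(=O)n2ccnc2)\C(=C/c2ccc(OC)cc2)C(=O)c2c(OCOC)cc(OC)cc2OCOC)cc1
F6 | step 8 | 1-(benzyloxy)-3,5-bis(methoxymethoxy)benzene | COCOc1cc(OCc2ccccc2)cc(OCOC)c1
F7 | step 8 | [4-(benzyloxy)-2,6-bis(methoxymethoxy)phenyl]lithium | [Li]c1c(OCOC)cc(OCc2ccccc2)cc1OCOC
F8 | step 8 | (2E,3E)-1-[4-(benzyloxy)-2,6-bis(methoxymethoxy)phenyl]-4-[4-methoxy-2,6-bis(methoxymethoxy)phenyl]-2,3-bis(4-methoxybenzylidene)butane-1,4-dione | COc1ccc(/C=C(C(=O)c2c(OCOC)cc(OCc3ccccc3)cc2OCOC)\C(=C/c2ccc(OC)cc2)C(=O)c2c(OCOC)cc(OC)cc2OCOC)cc1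
F9 | step 7 | (3E,4E,5Z)-5-[(4-methoxy-2-oxo-2H-pyran-6-yl)methylidene]-3,4-bis(4-methoxybenzylidene)dihydrofuran-2(3H)-one | COc1ccc(/C=C2/C(=O)O/C(=C\c3cc(OC)cc(=O)o3)/C2=C/c2ccc(OC)cc2)cc1
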